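In the runs so far, the small charge of G in teal stands as J in a larger share of itself than the large charge in grey. The decision is whether 12.0 mM of G is worth charging, and how long to leave it.

all flasks: D 20 mM
- teal: G 6 mM; run made earlier
- grey: G 24 mM; run made earlier
- flask: G 12.0 mM; time 15 d

- teal (time / d: J / %, D / %): 0.625: 23, 78; 1.67: 25, 77; 3.00: 25, 71; 5.00: 24, 75; 6.00: 23, 73; 10.0: 25, 76
- grey (time / d: J / %, D / %): 0.625: 57, 47; 1.67: 63, 34; 3.00: 65, 34; 5.00: 68, 35; 6.00: 66, 34; 10.0: 64, 33

(scatter of a reading: 1.5 percentage points)

- the J standing at 15 d, as a percentage of the D charged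
- amount of J if the flask were left three thousand times as long, in percent of the D charged

1. J stays flat within the scatter of 1.5 percentage points from 1.67 d to 10.0 d in both runs. Their means over that stretch are 4.88 mM for teal and 13.0 mM for grey.
2. G isn't read, so I assume that none stands on the plateau. Teal then gives 0.230 and grey 0.840 of what I call the waste ratio: mM of G charged not ending as J, for each mM of J standing. The ratio is larger in grey, so the richer charge wastes more.
3. I join these two ends by a straight line in G charged. At 12.0 mM it gives 0.433.
4. J is then G charged divided by one plus the ratio: 8.37 mM, or 41.9 % of D.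
5. My decision is to charge 12.0 mM and take the flask off at 15 d. The readings stop at 10.0 d, so they can't tell me how J keeps after that, and I give no long-time figure.

The forecast gives 43 % (39 % to 47 %) at 15 d and 43 % (35 % to 54 %) for the long wait, saying “Over very long times I expect the same value”.

The flask gives 42.0 % and 0 %.

    J → Z (k = 1.03 × 10⁻⁶ min⁻¹)
    2 G → X (k = 0.0940 M⁻¹ min⁻¹)
    D + G → J (k = 0.152 M⁻¹ min⁻¹)

At 15.0 d this flask holds 0 % of its G, the limiting reagent, so its waste ratio is 0.428. What the number 42.0 % doesn't show is the slow loss of J to Z: its half-life of 470 d is longer than 15 d, and J stands at 34.4 % after 150 d. For a neighbour charged with 7.2 mM of G, the same line gives a ratio of 0.270, hence 5.67 mM of J, or 28.3 %. That neighbour gives 28.6 %.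

The runs were generated by integration with constants of no real substance, and the scatter is random.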